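**Retrosynthetic overview**
- The target anhydride comes from an open-chain (S)-hydroxyalkyl citric acid by one-flask O-acetylation, cyclodehydration, β-elimination and loss of CO2 (alkylcitrate → alkylaconitic anhydride → alkyl(methyl)maleic anhydride, as in the presumed fungal pathway).
- The alkylcitric acid comes from its triethyl ester, assembled by cross-metathesis/hydrogenation of an alkenyl citrate triester with (S)-non-8-en-2-ol.
- The alkenyl citrate comes from an aldol-type union of the α-carbon of ethyl undec-10-enoate with the keto carbon of diethyl oxaloacetate (the bond made by alkylcitrate synthase).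
- (S)-Non-8-en-2-ol comes from (S)-propylene oxide and hex-5-enyl Grignard reagent; this is the only stereocentre that survives, taken from the chiral pool.
- Ring order: the single ring, the maleic anhydride, is formed last (step 5).

Assumption: diethyl oxaloacetate is used as the free diester, bought as such or washed free of its cheap sodium salt with dilute acid just before use (not counted as a step).

**Step 1**
Reactants: 1 (S)-2-methyloxirane [(S)-propylene oxide]; 2 6-bromohex-1-ene
Product: 4 (2S)-non-8-en-2-ol, via hex-5-enylmagnesium bromide 3 (not isolated)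
Conditions: 2, Mg, THF, 23–40 °C; then CuI (10 mol %), 1, THF, −30 → 0 °C; 1 M HCl work-up
Reagents that add atoms: none
Why: Copper-catalysed Grignard opening of a terminal epoxide is an SN2 attack at the unsubstituted CH2 carbon only, so the C–O stereocentre of 1 is never touched and appears unchanged as the (S)-carbinol.

**Step 2**
Reactants: 5 ethyl undec-10-enoate; 6 diethyl 2-oxobutanedioate (diethyl oxaloacetate)
Product: 9 triethyl 2-hydroxydodec-11-ene-1,2,3-tricarboxylate, via lithium ester enolate 7 (not isolated), via chlorozinc ester enolate 8 (not isolated)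
Conditions: LiN(iPr)2 (1.05 equiv), THF, −78 °C; ZnCl2 (1.1 equiv), −78 → −20 °C; 6 (1.3 equiv), −78 → 0 °C; 1 M HCl
Reagents that add atoms: none
Why: Proposed new method: the lithium enolate is transmetallated to the less basic, more oxophilic zinc enolate (the reactive species of a Reformatsky reaction), which should add through a chelated six-membered transition state to the very electrophilic keto carbonyl of the keto tautomer of 6 faster than it is protonated by the enol tautomer; the closest known reaction is the classical Reformatsky addition of α-bromo-ester-derived zinc enolates to oxaloacetate diesters, which gives citrate and α-alkylcitrate triesters, and the two new stereocentres form unselectively, which does not matter because both are erased in step 5.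

**Step 3**
Reactants: 9 triethyl 2-hydroxydodec-11-ene-1,2,3-tricarboxylate; 4 (2S)-non-8-en-2-ol (2.5 equiv)
Product: 11 triethyl (18S)-2,18-dihydroxynonadecane-1,2,3-tricarboxylate, via cross-metathesis alkene 10 (not isolated)
Conditions: second-generation Grubbs catalyst RuCl2(=CHPh)(H2IMes)(PCy3) (3 mol %), CH2Cl2, 40 °C, Ar sweep; then evaporate, EtOAc, Pd/C (10 wt %), H2 (1 atm), 23 °C
Reagents that add atoms: none
Why: Olefin cross-metathesis between two unhindered terminal alkenes (excess of the cheap alcohol 4, ethylene swept out) followed in the same flask by heterogeneous hydrogenation, which removes the E/Z question; the remote (S)-carbinol is not involved, and the two homodimers differ strongly in polarity from 11.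

**Step 4**
Reactants: 11 triethyl (18S)-2,18-dihydroxynonadecane-1,2,3-tricarboxylate
Product: 12 (18S)-2,18-dihydroxynonadecane-1,2,3-tricarboxylic acid
Conditions: KOH (6 equiv), EtOH/H2O 3:1, 60 °C; then 2 M HCl to pH 1, EtOAc extraction
Reagents that add atoms: potassium hydroxide, [K+].[OH-] (its oxygen ends up in each CO2H)
Why: Ordinary ester saponification by acyl–oxygen cleavage; citrate-type β-hydroxy acids are stable to warm alkali and the remote (S)-carbinol is untouched.

**Step 5**
Reactants: 12 (18S)-2,18-dihydroxynonadecane-1,2,3-tricarboxylic acid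
Product: 15 (2S)-16-(4-methyl-2,5-dioxo-2,5-dihydrofuran-3-yl)hexadecan-2-yl acetate, via acetylated alkylcitric anhydride 13 (not isolated), via alkylaconitic anhydride 14 (not isolated)
Conditions: Ac2O (8 equiv), pyridine, 23 °C, 6 h; then 100 °C, 2–3 h; evaporate with toluene, SiO2
Reagents that add atoms: acetic anhydride, CC(=O)OC(C)=O
Why: Citric-acid-type dehydrative decarboxylation, the chemical copy of the alkylcitrate → alkylaconitate → maleic anhydride biosynthesis: Ac2O/pyridine acetylates the (S)-carbinol on oxygen (retention) and closes the succinic anhydride over the alkyl-bearing carbon with acetylation of the tertiary hydroxyl (13), E1cB loss of AcOH gives the fully substituted maleic anhydride 14, its CH2CO2H is a vinylogous β-keto acid that loses CO2 on heating, and the resulting dienolate is reprotonated to the thermodynamically preferred methylmaleic anhydride; the same sequence turns citric acid into citraconic anhydride via aconitic anhydride, and long-chain α-alkylcitric acids into alkyl(methyl)maleic anhydrides.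

**Compound list**
1 | (S)-2-methyloxirane | C[C@H]1CO1 | starting material
2 | 6-bromohex-1-ene | C=CCCCCBr | starting material
3 | hex-5-enylmagnesium bromide (formed in the flask) | C=CCCCC[Mg]Br | intermediate
4 | (2S)-non-8-en-2-ol | C[C@H](O)CCCCCC=C | intermediate
5 | ethyl undec-10-enoate | C=CCCCCCCCCC(=O)OCC | starting material
6 | diethyl 2-oxobutanedioate | CCOC(=O)CC(=O)C(=O)OCC | starting material
7 | lithium enolate of 5 (formed in the flask; expected major geometry drawn) | [Li+].C=CCCCCCCC/C=C(/[O-])OCC | intermediate
8 | ethyl 2-(chlorozincio)undec-10-enoate, chlorozinc enolate of 5 (formed in the flask; C-bound form drawn, racemic) | CCOC(=O)C([Zn]Cl)CCCCCCCC=C | intermediate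
9 | triethyl 2-hydroxydodec-11-ene-1,2,3-tricarboxylate (racemic, both diastereomers) | CCOC(=O)CC(O)(C(=O)OCC)C(CCCCCCCC=C)C(=O)OCC | intermediate
10 | triethyl (11E,18S)-2,18-dihydroxynonadec-11-ene-1,2,3-tricarboxylate (formed in the flask; E/Z mixture, E drawn; C2/C3 unassigned) | CCOC(=O)CC(O)(C(=O)OCC)C(CCCCCCC/C=C/CCCCC[C@H](C)O)C(=O)OCC | intermediate
11 | triethyl (18S)-2,18-dihydroxynonadecane-1,2,3-tricarboxylate (C2/C3 mixture) | CCOC(=O)CC(O)(C(=O)OCC)C(CCCCCCCCCCCCCC[C@H](C)O)C(=O)OCC | intermediate
12 | (18S)-2,18-dihydroxynonadecane-1,2,3-tricarboxylic acid (C2/C3 mixture) | OC(=O)CC(O)(C(=O)O)C(CCCCCCCCCCCCCC[C@H](C)O)C(=O)O | intermediate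
13 | 2-[3-(acetyloxy)-4-[(15S)-15-(acetyloxy)hexadecyl]-2,5-dioxooxolan-3-yl]acetic acid (formed in the flask; ring centres unassigned) | CC(=O)O[C@@H](C)CCCCCCCCCCCCCCC1C(=O)OC(=O)C1(CC(=O)O)OC(C)=O | intermediate
14 | 2-[4-[(15S)-15-(acetyloxy)hexadecyl]-2,5-dioxo-2,5-dihydrofuran-3-yl]acetic acid (formed in the flask) | CC(=O)O[C@@H](C)CCCCCCCCCCCCCCC1=C(CC(=O)O)C(=O)OC1=O | intermediate
15 | (2S)-16-(4-methyl-2,5-dioxo-2,5-dihydrofuran-3-yl)hexadecan-2-yl acetate | CC(=O)O[C@@H](C)CCCCCCCCCCCCCCC1=C(C)C(=O)OC1=O | target

**Count**
Total steps: 5. Longest linear sequence: 4 steps (5 → 9 → 11 → 12 → 15, or 1 → 4 → 11 → 12 → 15).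

**Steps most likely to fail, with fallbacks**

Step 2 (zinc-enolate aldol onto oxaloacetate). Diethyl oxaloacetate is largely enolised, so proton transfer to the enolate can beat addition and the yield may be low. The fallback reverses the order of bond formation. It sets out from 5: crossed Claisen condensation with diethyl oxalate (NaOEt, EtOH/Et2O, 0 → 23 °C) gives diethyl 2-(non-8-en-1-yl)-3-oxobutanedioate F1. Its keto group then takes up the Reformatsky reagent from ethyl bromoacetate and activated Zn dust (THF, reflux; dilute HCl work-up), the way fluoro- and alkyl-citrate triesters have classically been made. The route is rejoined at 9.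

Step 5 (one-flask dehydration/decarboxylation/acetylation). Two things could go wrong. The anhydride could close over the unsubstituted arm, so that the wrong carboxyl is lost and a chain-extended monoalkylmaleic anhydride results. The free carbinol could also acylate intermolecularly before it is acetylated. The fallback avoids the decarboxylation altogether. It sets out from 5: LiN(iPr)2, THF, −78 °C, then ethyl pyruvate gives diethyl 2-hydroxy-2-methyl-3-(non-8-en-1-yl)butanedioate F4. Cross-metathesis with 4 under the step 3 conditions gives diethyl 2-hydroxy-3-[(8E,15S)-15-hydroxyhexadec-8-en-1-yl]-2-methylbutanedioate F5, hydrogenated in the same flask to diethyl 2-hydroxy-3-[(15S)-15-hydroxyhexadecyl]-2-methylbutanedioate F6. Saponification (KOH, then HCl) gives 2-hydroxy-3-[(15S)-15-hydroxyhexadecyl]-2-methylbutanedioic acid F7. Ac2O/pyridine at 23 → 100 °C then acetylates both hydroxyls, closes the anhydride and eliminates AcOH by E1cB. The route is rejoined at 15.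

Step 3 (cross-metathesis/hydrogenation). The metathesis is statistical, and the polar, chelating hydroxy triester 9 may slow the ruthenium catalyst; Ru–H species could also isomerise the alkene before it is reduced. The fallback moves the metathesis ahead of the aldol. It sets out from 4 and 5 (5 in threefold excess): the same catalyst gives ethyl (10E,17S)-17-hydroxyoctadec-10-enoate F2, hydrogenated in the same flask (Pd/C, H2) to ethyl (17S)-17-hydroxyoctadecanoate F3. Its alkoxide/enolate dianion (LiN(iPr)2, 2.1 equiv, THF, −78 °C; then ZnCl2) is added to 6 as in step 2. The route is rejoined at 11.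

**Further compounds**
F1 | step 2 | diethyl 2-(non-8-en-1-yl)-3-oxobutanedioate (racemic) | CCOC(=O)C(=O)C(CCCCCCCC=C)C(=O)OCC
F2 | step 3 | ethyl (10E,17S)-17-hydroxyoctadec-10-enoate (E/Z mixture, E drawn) | C[C@H](O)CCCCC/C=C/CCCCCCCCC(=O)OCC
F3 | step 3 | ethyl (17S)-17-hydroxyoctadecanoate | C[C@H](O)CCCCCCCCCCCCCCCC(=O)OCC
F4 | step 5 | diethyl 2-hydroxy-2-methyl-3-(non-8-en-1-yl)butanedioate (diastereomer mixture) | CCOC(=O)C(C)(O)C(CCCCCCCC=C)C(=O)OCC
F5 | step 5 | diethyl 2-hydroxy-3-[(8E,15S)-15-hydroxyhexadec-8-en-1-yl]-2-methylbutanedioate (E/Z mixture, E drawn) | CCOC(=O)C(C)(O)C(CCCCCCC/C=C/CCCCC[C@H](C)O)C(=O)OCC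
F6 | step 5 | diethyl 2-hydroxy-3-[(15S)-15-hydroxyhexadecyl]-2-methylbutanedioate | CCOC(=O)C(C)(O)C(CCCCCCCCCCCCCC[C@H](C)O)C(=O)OCC
F7 | step 5 | 2-hydroxy-3-[(15S)-15-hydroxyhexadecyl]-2-methylbutanedioic acid | OC(=O)C(C)(O)C(CCCCCCCCCCCCCC[C@H](C)O)C(=O)O
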